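Assumption: the target has no stereogenic element (no stereocentre, and rotation about the two aryl–O bonds is fast at room temperature), so the achiral compound as drawn is the single species asked for. Compounds 1 and 2 are taken as commercial.

Numbering used throughout: 1 = 2,4-dibromophenol; 2 = 3,5-dibromo-2-hydroxybenzaldehyde; 3 = dienone formed in the flask in step 1; 4 = coupled phenol aldehyde; 5 = its methyl ether; 6 = aryl formate formed in the flask in step 3; 7 = target.

## Analysis of the target

- The target is a tetrabrominated diphenyl ether: two benzene rings joined by one oxygen, with no further ring and no chain. Ring A is numbered C1 (bridging O), C2 (OMe), C3 (Br), C5 (Br); ring B is numbered C1' (bridging O), C2' (OH), C4' (Br), C6' (Br).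
- There is no stereocentre, and the tri-ortho-substituted ether axis (OMe on one side, OH and Br on the other) is not a stable stereogenic axis.
- The two rings look alike but are not. In ring A the bromines are ortho and para to the methoxy oxygen and meta to the bridge. In ring B they are ortho and para to the bridging oxygen and meta to the hydroxyl. One bromination of a symmetric bisphenol therefore cannot give both patterns, and the two oxygens next to the bridge must be told apart (Me against H).
- The feature that invites the key move: the bridging oxygen is a phenolic oxygen of ring B whose three ortho/para carbons (C2', C4', C6') are all substituted. It is bonded to C1 of ring A, which is the only unsubstituted ortho/para carbon of a 2,4-dibromophenol (O at C2, Br at C3 and C5). This is the signature of an oxidative O–H/C–H coupling of two bromophenols, the presumed biosynthetic origin of this family.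
- Sensitive groups are the four aryl C–Br bonds (no Pd(0) or Ni(0), no organolithium, no hydrogenolysis) and the free phenol once the ether exists.
- The difficulty is to make a hindered C–O bond between two electron-poor rings with the right regiochemistry on both, and to differentiate the two flanking oxygens, in very few steps.

## Retrosynthetic reasoning

**7 to 5 (through 6).** The C2'–OH bond of ring B is traced back to a C2'–CHO bond (Baeyer–Villiger oxidation, then cleavage of formate 6). This is done because it turns ring B into the commercial aldehyde 2, and because the oxygen at C2' then does not yet exist when the ring-A oxygen is methylated, so no protecting group is needed. The formyl group also blocks its carbon and lowers the nucleophilicity of ring B during the coupling.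

**5 to 4.** The O–CH3 bond is cut. In 4 the ring-A hydroxyl is the only phenol, so the methylation cannot go to the wrong oxygen.

**4 to 1 + 2.** The bond between C1 of ring A and the bridging oxygen is cut, so that the oxygen stays with ring B (it is the phenol oxygen of 2) and ring A becomes 1 with hydrogen at the coupling carbon. The cut is made here and not at C1'–O because C1 is the one hydrogen-bearing ortho/para carbon of 1, whereas 2 has none; the substitution pattern of the two phenols therefore encodes the regiochemistry. What is gained is that both halves are shelf phenols in their native oxidation state, with no halogen, metal or leaving group at the coupling atoms. The forward reaction must remove the O–H hydrogen of 2 and the C6–H hydrogen of 1 and join O to C, a union of two nucleophilic partners that calls for an anode.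

## Alternatives that were turned down

**Alternative 1: (the textbook route).**
- Disconnection: the C1'–O bond in the polar sense, with ring B as electrophile.
- Forward key step: SNAr of the phenoxide of 3,5-dibromo-2-methoxyphenol A1 on 3,5-dibromo-2-fluorobenzaldehyde A2 (K2CO3, DMF), which would give 5 directly.
- Reason turned down: A1 must first be made from 2 in two steps (O-methylation, Baeyer–Villiger oxidation), so the sequence is four steps with two separate aldehyde-to-phenol oxidations, against three here. Every substituent is carried in prefunctionalised. The substitution takes place at a carbon flanked by CHO and Br with a phenoxide that carries an ortho OMe, which is the most hindered site of both rings. It is reliable but longer, and it ignores the relationship between the two rings.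

**Alternative 2:**
- Disconnection: the C1–O bond of ring A, with C1 as a carbene carbon.
- Forward key step: Rh2(OAc)4-catalysed O–H insertion of the carbenoid from 2,4-dibromo-6-diazocyclohexa-2,4-dien-1-one A4 (by diazotisation of 2-amino-4,6-dibromophenol A3) into the phenol of 2, which would give 4 regiospecifically.
- Reason turned down: α-oxo carbenes of this kind contract by Wolff rearrangement to a cyclopentadienyl ketene. The carbenoid would meet a weakly nucleophilic, internally hydrogen-bonded OH next to a formyl group that can form a carbonyl ylide. A4 belongs to the shock-sensitive diazo oxides. Two steps are needed to reach 4 instead of one.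

**Alternative 3:**
- Disconnection: all four C–Br bonds.
- Forward key step: fourfold electrophilic bromination of 2-(2-hydroxyphenoxy)benzaldehyde A5. The hydroxyl directs on ring A (C3, C5), and the bridging oxygen, reinforced by the meta-directing formyl group, directs on ring B (C4', C6'), which would give 4.
- Reason turned down: the first three substitutions are fast, but the fourth (C6', ortho to the bridge) must occur on a ring that already carries CHO and Br and whose aryloxy donor has been weakened by the dibrominated ring A. The forcing conditions invite oxidation of the aldehyde and ipso attack on ring A, and would give mixtures of tri- and tetrabromides. The ether bond would still come from an SNAr step, and the count is again four steps.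

Key step: step 1

## Route

Step 1
Reactants: 1 2,4-dibromophenol; 2 3,5-dibromo-2-hydroxybenzaldehyde
Product: 4 3,5-dibromo-2-(3,5-dibromo-2-hydroxyphenoxy)benzaldehyde, via aryloxycyclohexadienone 3 (not isolated)
Conditions: undivided cell, boron-doped diamond anode, Pt cathode, constant current (ca. 5 mA cm−2, ca. 2.2 F per mol of 1), Bu3MeN+ MeOSO3− (0.1 M), HFIP, 40 °C; 2 (4 equiv) in the cell, 1 (1 equiv) fed by syringe pump during the electrolysis
Reagents that add atoms: none
Why: Anodic oxidation in HFIP converts both phenols into phenoxyl radicals by proton-coupled electron transfer, and HFIP keeps these radicals alive long enough to cross-terminate while protons are reduced to H2 at the cathode. The radical from 2 carries its spin on O and on C1, C3 and C5, all of which are substituted (CHO, Br, Br), so any bond it makes through carbon gives a dienone that cannot tautomerise and reverts; it can end productively only through oxygen. The radical from 1 has spin at C2, C4 and C6 and only C6 bears hydrogen, so O–C6 coupling gives dienone 3, whose enolisation to phenol 4 is irreversible and creates the ether bond between C1 of ring A and the oxygen on C1' of ring B. The closest known reaction types are the anodic oxidative coupling of halogenated phenols to diaryl ethers and the oxidative (enzymatic or manganese oxide) C–H/O–H dimerisation of 1 itself, which is the presumed biosynthetic coupling of this family. No ring is closed and no stereocentre is set: the sp3 carbon of 3 is racemic and is erased by tautomerisation. The step needs cross-coupling over homo-coupling, which should be secured by keeping 2 in fourfold excess (recoverable) and feeding 1 slowly, so that each radical of 1 is born in a pool of the carbon-blocked radical of 2. It also needs C6 over the bromine-bearing C2 and C4 of 1, which should be secured because only the C6 adduct can rearomatise by a hydrogen shift and because the non-basic medium shuts down the bromide-displacing radical-anion chain that would link the rings at C4.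

Step 2
Reactants: 4 3,5-dibromo-2-(3,5-dibromo-2-hydroxyphenoxy)benzaldehyde
Product: 5 3,5-dibromo-2-(3,5-dibromo-2-methoxyphenoxy)benzaldehyde
Conditions: MeI (1.5 equiv), K2CO3 (1.5 equiv), acetone, 23 °C
Reagents that add atoms: iodomethane (MeI), CI
Why: Williamson O-methylation of the only phenol in the molecule; the ortho,para-dibrominated phenol is acidic enough to be fully ionised by K2CO3, and the low temperature is chosen so that alkylation outruns any aryl migration in the phenoxide.

Step 3
Reactants: 5 3,5-dibromo-2-(3,5-dibromo-2-methoxyphenoxy)benzaldehyde
Product: 7 3,5-dibromo-2-(3,5-dibromo-2-methoxyphenoxy)phenol, via aryl formate 6 (not isolated)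
Conditions: mCPBA, CH2Cl2, 40 °C; aqueous NaHCO3/Na2S2O3 wash; then K2CO3 (0.1 equiv), MeOH, 23 °C
Reagents that add atoms: 3-chloroperoxybenzoic acid (mCPBA), O=C(OO)c1cccc(Cl)c1
Why: Baeyer–Villiger (Dakin-type) oxidation of an ortho-oxygenated benzaldehyde: in the Criegee adduct ring B should migrate in preference to hydride because the lone pair of the ortho bridging oxygen stabilises the migrating ipso carbon, and the resulting formate 6 is cleaved by methanolysis. The C–Br bonds, the methyl ether and the diaryl ether are inert to peracid, and the phenoxide of 7 cannot undergo aryl migration because ring A is not activated.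

## Compound list

1 | 2,4-dibromophenol | Oc1ccc(Br)cc1Br | starting material
2 | 3,5-dibromo-2-hydroxybenzaldehyde | O=Cc1cc(Br)cc(Br)c1O | starting material
3 | 3,5-dibromo-2-[(3,5-dibromo-2-oxocyclohexa-3,5-dien-1-yl)oxy]benzaldehyde (racemic, formed in the flask) | O=C1C(Br)=CC(Br)=CC1Oc1c(Br)cc(Br)cc1C=O | intermediate
4 | 3,5-dibromo-2-(3,5-dibromo-2-hydroxyphenoxy)benzaldehyde | O=Cc1cc(Br)cc(Br)c1Oc1cc(Br)cc(Br)c1O | intermediate
5 | 3,5-dibromo-2-(3,5-dibromo-2-methoxyphenoxy)benzaldehyde | COc1c(Br)cc(Br)cc1Oc1c(Br)cc(Br)cc1C=O | intermediate
6 | 3,5-dibromo-2-(3,5-dibromo-2-methoxyphenoxy)phenyl formate (formed in the flask) | COc1c(Br)cc(Br)cc1Oc1c(Br)cc(Br)cc1OC=O | intermediate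
7 | 3,5-dibromo-2-(3,5-dibromo-2-methoxyphenoxy)phenol | COc1c(Br)cc(Br)cc1Oc1c(O)cc(Br)cc1Br | target

## Step count and risk

Total step count: 3. Longest linear sequence: 3 steps (1 to 4 to 5 to 7; 2 enters in step 1).

**Step 1 (key step).**
- What may go wrong: homo-coupling of 1 through O–C6 or C6–C6 bond formation may compete with the cross-coupling. The product phenol, itself a carbon-blocked phenol, may be re-oxidised, enter the radical pool and be arylated further. Coupling at the bromine-bearing carbons of 1 followed by loss of bromine may give para-linked or debrominated ethers.
- Fallback: this forms the same C1–O bond by ligand coupling at iodine(III) instead of by oxidation of two phenols. It sets out from 1. Iodination at the free ortho carbon (NIS, cat. TsOH, MeCN) should give 2,4-dibromo-6-iodophenol F1. O-Methylation (MeI, K2CO3, acetone) should give 1,5-dibromo-3-iodo-2-methoxybenzene F2. One-pot oxidation and arylation (mCPBA, TsOH·H2O, MeCN, then 1,3,5-trimethoxybenzene) should give (3,5-dibromo-2-methoxyphenyl)(2,4,6-trimethoxyphenyl)iodonium 4-methylbenzenesulfonate F3. The phenoxide of 2 (K2CO3, MeCN, 60 °C) should then take the ring-A aryl group from F3, with the trimethoxyphenyl group as the ligand that is not transferred. The sequence comes back to the route at 5, so that step 2 is no longer needed.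

**Step 3.**
- What may go wrong: migration of hydride instead of ring B in the Criegee adduct would lead to the benzoic acid. The risk arises because ring B carries two bromines and its ortho donor is an aryloxy group, weaker than an alkoxy group. Addition of the peracid to the hindered formyl group may also be slow.
- Fallback: this brings the C2' oxygen in as a benzyl ether, so that no carbon-to-oxygen migration is needed. It sets out from 1. 2-(Benzyloxy)phenol F4 would be dibrominated ortho and para to its hydroxyl (NBS, 2 equiv, cat. i-Pr2NH, CH2Cl2) to 2-(benzyloxy)-4,6-dibromophenol F5. F5 takes the place of 2 in the electrolysis of step 1 with 1 and should give 2-[2-(benzyloxy)-4,6-dibromophenoxy]-4,6-dibromophenol F6. Methylation (MeI, K2CO3, acetone) should give 1-(benzyloxy)-3,5-dibromo-2-(3,5-dibromo-2-methoxyphenoxy)benzene F7. Debenzylation (BCl3, pentamethylbenzene, CH2Cl2, −78 °C), which leaves the methyl ether and the C–Br bonds alone, comes back to the route at 7.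

**Step 2.**
- What may go wrong: in the phenoxide of 4, ring B may migrate from one oxygen of ring A to the other through a spiro Meisenheimer adduct (Smiles-type shift), because its ipso carbon C1' is activated by the ortho formyl group. Methylation of the rearranged phenoxide would give the regioisomeric methyl ether. Alkylation of the hindered, delocalised phenoxide may also be slow.
- Fallback: this removes the activation before any base is used. It sets out from 4. Acetalisation (HC(OMe)3, cat. TsOH, MeOH) should give 2,4-dibromo-6-[2,4-dibromo-6-(dimethoxymethyl)phenoxy]phenol F8. Methylation (MeI, K2CO3, acetone) should give 1,5-dibromo-2-(3,5-dibromo-2-methoxyphenoxy)-3-(dimethoxymethyl)benzene F9. Mild hydrolysis (aqueous HCl, THF) comes back to the route at 5.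

## Further compounds

F1 | step 1 | 2,4-dibromo-6-iodophenol | Oc1c(Br)cc(Br)cc1I
F2 | step 1 | 1,5-dibromo-3-iodo-2-methoxybenzene | COc1c(Br)cc(Br)cc1I
F3 | step 1 | (3,5-dibromo-2-methoxyphenyl)(2,4,6-trimethoxyphenyl)iodonium 4-methylbenzenesulfonate | COc1cc(OC)c([I+]c2cc(Br)cc(Br)c2OC)c(OC)c1.Cc1ccc(cc1)S(=O)(=O)[O-]
F4 | step 3 | 2-(benzyloxy)phenol | Oc1ccccc1OCc1ccccc1
F5 | step 3 | 2-(benzyloxy)-4,6-dibromophenol | Oc1c(Br)cc(Br)cc1OCc1ccccc1
F6 | step 3 | 2-[2-(benzyloxy)-4,6-dibromophenoxy]-4,6-dibromophenol | Oc1c(Br)cc(Br)cc1Oc1c(Br)cc(Br)cc1OCc1ccccc1
F7 | step 3 | 1-(benzyloxy)-3,5-dibromo-2-(3,5-dibromo-2-methoxyphenoxy)benzene | COc1c(Br)cc(Br)cc1Oc1c(Br)cc(Br)cc1OCc1ccccc1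
F8 | step 2 | 2,4-dibromo-6-[2,4-dibromo-6-(dimethoxymethyl)phenoxy]phenol | COC(OC)c1cc(Br)cc(Br)c1Oc1cc(Br)cc(Br)c1O
F9 | step 2 | 1,5-dibromo-2-(3,5-dibromo-2-methoxyphenoxy)-3-(dimethoxymethyl)benzene | COC(OC)c1cc(Br)cc(Br)c1Oc1cc(Br)cc(Br)c1OC
A1 | alternative 1 | 3,5-dibromo-2-methoxyphenol | COc1c(Br)cc(Br)cc1O
A2 | alternative 1 | 3,5-dibromo-2-fluorobenzaldehyde | O=Cc1cc(Br)cc(Br)c1F
A3 | alternative 2 | 2-amino-4,6-dibromophenol | Nc1cc(Br)cc(Br)c1O
A4 | alternative 2 | 2,4-dibromo-6-diazocyclohexa-2,4-dien-1-one | [N-]=[N+]=C1C=C(Br)C=C(Br)C1=O
A5 | alternative 3 | 2-(2-hydroxyphenoxy)benzaldehyde | O=Cc1ccccc1Oc1ccccc1O
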